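**Retrosynthetic overview**
1. Building blocks: catechol 1, masked as its bis-TBS ether 2, and hexadecyl acrylate 3. Compound 3 already carries the ester C–O bond and the C16 chain.
2. Key disconnection: the C(aryl)–CH2 bond of protected ester 4. It is made by a new redox-neutral, palladium-catalysed C–H addition of 2 across 3.
3. Last disconnection: the two O–Si bonds of 4, cleaved with buffered fluoride to give target 5.
4. Rings: the only ring is the benzene ring (ring A). It is bought with 1, so no ring is formed.

Assumption: the target has no stereocentre and no stereogenic double bond, so it is achiral and needs no stereocontrol.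

**Step 1**
Reactants: 1 catechol (benzene-1,2-diol)
Product: 2 catechol bis(tert-butyldimethylsilyl) ether (1,2-bis[(tert-butyldimethylsilyl)oxy]benzene)
Conditions: TBSCl (2.4 equiv), imidazole (5 equiv), DMF, rt, 16 h
Reagents that add atoms: tert-butyldimethylsilyl chloride (TBSCl), CC(C)(C)[Si](C)(C)Cl
Why: Imidazole-promoted O-silylation (nucleophilic substitution at silicon) of both phenols is routine and high-yielding in DMF, and the two bulky OTBS groups later shield C3 and C6 of ring A.

**Step 2**
Reactants: 2 catechol bis(tert-butyldimethylsilyl) ether (1.0 equiv); 3 hexadecyl acrylate (1.3 equiv)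
Product: 4 hexadecyl 3-{3,4-bis[(tert-butyldimethylsilyl)oxy]phenyl}propanoate
Conditions: Pd(OAc)2 (5 mol %), [2,2'-bipyridin]-6(1H)-one (6 mol %), PivOH (30 mol %), BHT (1 mol %), (CF3)2CHOH/ClCH2CH2Cl 1:3, 90 °C, N2, 24 h
Reagents that add atoms: none
Why: Proposed new method: a redox-neutral, non-directed C–H conjugate addition (hydroarylation) of an arene to an acrylate at divalent palladium bearing a cooperating bipyridone ligand, in which the deprotonated pyridone oxygen removes the C4–H of 2 by concerted metalation–deprotonation (C3 and C6 are blocked by the flanking OTBS groups and C4 and C5 are equivalent, so one regioisomer results), the aryl–palladium species undergoes 2,1-insertion of 3 to place the aryl group on the β-carbon, the N,N-chelate together with oxa-π-allyl binding of the resulting palladium enolate leaves no free cis site for β-hydride elimination, and the ligand O–H created in the C–H cleavage step protonates the enolate to release 4 and regenerate the catalyst without any oxidant; the closest known reaction types are the non-directed Fujiwara–Moritani olefination with pyridone ligands and the Pd(OAc)2/2,2'-bipyridine conjugate addition of arylboronic acids to acrylates, merged here so that a C–H bond takes the place of the C–B bond.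

**Step 3**
Reactants: 4 hexadecyl 3-{3,4-bis[(tert-butyldimethylsilyl)oxy]phenyl}propanoate
Product: 5 hexadecyl 3-(3,4-dihydroxyphenyl)propanoate (target)
Conditions: TBAF (2.2 equiv), AcOH (2.4 equiv), THF, 0 °C, Ar, 30 min
Reagents that add atoms: none
Why: Fluoride-induced desilylation, driven by the strong Si–F bond, cleaves aryl silyl ethers within minutes at 0 °C, and the acetic acid buffer keeps the medium non-basic so the hexadecyl ester stays intact and the catechol is not oxidised as its anion.

**Compound list**
1 | catechol (benzene-1,2-diol) | Oc1ccccc1O | starting material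
2 | catechol bis(tert-butyldimethylsilyl) ether (1,2-bis[(tert-butyldimethylsilyl)oxy]benzene) | CC(C)(C)[Si](C)(C)Oc1ccccc1O[Si](C)(C)C(C)(C)C | intermediate
3 | hexadecyl acrylate (hexadecyl prop-2-enoate) | CCCCCCCCCCCCCCCCOC(=O)C=C | starting material
4 | hexadecyl 3-{3,4-bis[(tert-butyldimethylsilyl)oxy]phenyl}propanoate | CCCCCCCCCCCCCCCCOC(=O)CCc1ccc(O[Si](C)(C)C(C)(C)C)c(O[Si](C)(C)C(C)(C)C)c1 | intermediate
5 | hexadecyl 3-(3,4-dihydroxyphenyl)propanoate | CCCCCCCCCCCCCCCCOC(=O)CCc1ccc(O)c(O)c1 | target

Total step count: 3
Longest linear sequence: 3 steps (1 → 2 → 4 → 5)

**Three steps most likely to fail**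

Step 2, the proposed new step.
- The palladium enolate may undergo β-hydride elimination faster than protonation. That would give the cinnamate-type ester and zerovalent palladium.
- C–H cleavage by a chelated palladium centre may be too slow with the arene as limiting reagent.
- Compound 3 may oligomerise at 90 °C.
- The fallback uses known chemistry, sets out from 2 and comes back to the route at 4. Sterically controlled iridium-catalysed C–H borylation of 2 ([Ir(OMe)(cod)]2 1.5 mol %, 4,4'-di-tert-butyl-2,2'-bipyridine 3 mol %, B2pin2 1.0 equiv, THF, 80 °C) functionalises the only unhindered position. This gives 2-{3,4-bis[(tert-butyldimethylsilyl)oxy]phenyl}-4,4,5,5-tetramethyl-1,3,2-dioxaborolane F1. Rhodium-catalysed conjugate addition of the Hayashi–Miyaura type of F1 to 3 ([Rh(OH)(cod)]2 2.5 mol %, dioxane/H2O 10:1, 60 °C, no added base so the aryl silyl ethers survive) then gives 4.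

Step 3.
- The free catechol is air-sensitive. Any unbuffered fluoride would form the catecholate, which oxidises to the quinone and can also attack the ester.
- The fallback sets out from 4 and comes back at 5. Lewis-acid-catalysed exchange of silyl for acetyl (Ac2O 4 equiv, Bi(OTf)3 2 mol %, CH2Cl2, rt) avoids fluoride and free phenoxide altogether. It gives the air-stable, chromatographable hexadecyl 3-(3,4-diacetoxyphenyl)propanoate F2.
- The two activated aryl acetates of F2 are then removed chemoselectively by hydrazinolysis (N2H4·H2O 2.2 equiv, THF, 0 °C). These reducing conditions leave the alkyl ester untouched and give 5.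

Step 1.
- The second silylation takes place next to an OTBS group already in place. It may stall at the mono-ether, and chloride or imidazole residues carried forward could poison the palladium catalyst of step 2.
- The fallback sets out from 1 and comes back at 2. It uses B(C6F5)3-catalysed dehydrogenative Si–O coupling of 1 with tert-butyldimethylsilane (2.2 equiv, B(C6F5)3 2 mol %, toluene, rt).
- This replaces substitution at a chlorosilane by hydrosilane activation and gives 2 free of salts. It makes no new compound (F0).

**Further compounds**
F1 | step 2 | 2-{3,4-bis[(tert-butyldimethylsilyl)oxy]phenyl}-4,4,5,5-tetramethyl-1,3,2-dioxaborolane | CC(C)(C)[Si](C)(C)Oc1ccc(cc1O[Si](C)(C)C(C)(C)C)B1OC(C)(C)C(C)(C)O1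
F2 | step 3 | hexadecyl 3-(3,4-diacetoxyphenyl)propanoate | CCCCCCCCCCCCCCCCOC(=O)CCc1ccc(OC(C)=O)c(OC(C)=O)c1
F0 | step 1 | none | none
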